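The target is the wanted species and the isomer of the product is the unwanted one. The three flasks below differ in temperature, and what is asked is the target's share of the two, its selectivity, at the end.

| flask | starting material | coupling partner | protic impurity | catalyst | added ligand | temperature | remark | time |
|---|---|---|---|---|---|---|---|---|
| Thursday's | 0.80 M | 1.2 equiv | 0.016 M | 0.14 mol% | 1.8 mM | −25 °C | run made earlier |  |
| Sunday's | 0.80 M | 1.2 equiv | 0.016 M | 0.14 mol% | 2.6 mM | 0 °C | run made earlier |  |
| Friday's | 0.80 M | 1.8 equiv | 0.016 M | 0.14 mol% | 3.5 mM | −25 °C | run made earlier |  |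
| autumn | 0.80 M | 1.20 equiv | 0.0160 M | 0.14 mol% | 3.5 mM | −20 °C |  | 2.0 h |
| midnight | 0.80 M | 1.20 equiv | 0.0160 M | 0.14 mol% | 3.5 mM | 0 °C |  | 2.0 h |
| summer | 0.80 M | 1.20 equiv | 0.0160 M | 0.14 mol% | 3.5 mM | 20 °C |  | 2.0 h |

| run | time / min | target / % | isomer of the product / % | starting material / % |
|---|---|---|---|---|
| Thursday's | 6.00 | 0 | 0 | 99.8 |
| Thursday's | 10.0 | 1.3 | 2.3 | 98.9 |
| Thursday's | 20.0 | 0 | 0 | 98.0 |
| Thursday's | 40.0 | 0.4 | 0 | 100.0 |
| Thursday's | 80.0 | 2.1 | 0 | 97.6 |
| Sunday's | 2.00 | 0.9 | 0 | 98.5 |
| Sunday's | 8.00 | 5.3 | 0 | 96.5 |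
| Sunday's | 12.0 | 6.7 | 0 | 93.8 |
| Sunday's | 20.0 | 9.6 | 2.2 | 90.8 |
| Sunday's | 30.0 | 13.2 | 0.7 | 85.3 |
| Friday's | 15.0 | 1.6 | 0 | 99.6 |
| Friday's | 30.0 | 1.0 | 0 | 98.5 |
| Friday's | 40.0 | 1.6 | 0 | 98.1 |
| Friday's | 60.0 | 1.0 | 0.9 | 97.4 |
| Friday's | 80.0 | 2.4 | 1.2 | 95.4 |

(readings scatter by 1 percentage point)

- the best flask by share of target in all that became target or isomer of the product; "all alike" if 1.5 percentage points covers them all (autumn / midnight / summer / all alike)
- share of target in all that became target or isomer of the product, autumn
- share of target in all that became target or isomer of the product, midnight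
- share of target in all that became target or isomer of the product, summer

This reckoning assumes that c(isomer)/c(target) starts at zero and rises with conversion on one slope in all three flasks. On that assumption, a warmer flask that has converted further beats autumn if the slope is zero or below. Sunday's last two readings test this. Their isomer sums to 2.9 percentage points, where such a sum scatters by 1.4 points, so the test is thin. They give the drift s, which is c(isomer)/c(target) per unit of converted fraction X: 1.06.

share = 1 / (1 + s·X)

Midnight, repeating Sunday's fractional loss over the time: X = 47.1 %, share 66.6 %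

Autumn, scaling Thursday's loss to the time, though Thursday's bath was colder: X = 3.60 %, share 96.3 %

Summer, taking X = 1 as the ceiling: share 48.4 %

Midnight stands further along than autumn, so with s above zero this reckoning puts autumn first.

The forecast differs. It names midnight, with 90 % for autumn, 91 % for midnight and 87 % for summer. It expects that at the warmest bath “isomerisation of the target would probably lower the share”.

The flasks give 96.9 % for autumn, 83.8 % for midnight and 47.0 % for summer, so autumn is best.

    catalyst + added ligand ⇌ idle complex, settled at all times (K = 580 /M, ΔH = −22.0 kJ/mol)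
    starting material + coupling partner ⇌ isomer of the product (K = 4.80 /M, k = 2.60 × 10⁻⁵ /M/s, Ea = 78.0 kJ/mol, ΔH = −43.0 kJ/mol)
    target + catalyst ⇌ isomer of the product + catalyst, rate k3*[catalyst]*[target] forward; the back reaction follows from the equilibrium constant (k = 0.680 /M/s, Ea = 52.0 kJ/mol)
    coupling partner + protic impurity → quenched reagent (k = 0.0210 /M/s, Ea = 58.0 kJ/mol)
    starting material + coupling partner ⇌ target (K = 3.60 /M, k = 7.40 × 10⁻⁴ /M/s, Ea = 68.0 kJ/mol, ΔH = −40.0 kJ/mol)
    (constants at 20 °C)

The forecast and the flasks part on the drift. The drift s at 2.00 h comes to 0.540 in autumn and 0.479 in midnight, and neither is near zero. A neighbour flask, midnight with 2.10 mM of added ligand, holds 38.7 % of its catalyst free against 25.1 %. Scaling s by that ratio gives 0.738, and at its conversion of 40.5 % the share reckons to 77.0 %. The neighbour flask gives 78.1 %.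

The numbers in the tables are simulated for an exercise; scatter was added.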